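**Retrosynthetic overview**
1. Target 12 ⇒ Na⁺/H⁺ exchange and global O‑debenzylation ⇒ sodium 5,7,4'‑tri‑O‑benzylluteolin 3'‑sulfate 10 ⇒ O‑sulfation of flavone 8, in which the 3'‑OH is the only free hydroxyl.
2. The γ‑pyranone C ring is the only ring built (rings A and B are bought). Its O1–C2 bond comes from iodine‑catalysed oxidative cyclisation of 2'‑hydroxychalcone 6.
3. Chalcone 6 ⇒ intermolecular Claisen–Schmidt aldol condensation of acetophenone 2 with aldehyde 4. This is the key C–C bond and becomes C2–C3 of the flavone.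
4. 2 ⇐ phloroacetophenone 1 by chelation‑controlled 4,6‑di‑O‑benzylation. 4 ⇐ protocatechualdehyde 3 by acidity‑controlled 4‑O‑benzylation.

Assumption: the target has no stereocentre, so there is no enantiomer to control, and it is wanted as the free hydrogen sulfate as drawn. Sodium salt 11 is the bench‑stable storage form.

**Step 1**
Reactants: 1 2',4',6'-trihydroxyacetophenone
Product: 2 1-[2,4-bis(benzyloxy)-6-hydroxyphenyl]ethan-1-one
Conditions: BnBr (2.05 equiv), K2CO3 (2.2 equiv), DMF, 25 → 50 °C, 6 h; recrystallisation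
Reagents that add atoms: benzyl bromide BrCc1ccccc1
Why: Williamson etherification in which the 4‑OH and one ortho‑OH are alkylated while the last ortho‑OH, locked in a strong hydrogen bond to the ketone, stays free when only two equivalents of halide are offered; no stereocentre is formed.

**Step 2**
Reactants: 3 3,4-dihydroxybenzaldehyde
Product: 4 4-(benzyloxy)-3-hydroxybenzaldehyde
Conditions: BnBr (1.05 equiv), NaHCO3 (1.5 equiv), DMF, 40 °C, 20 h; chromatography or crystallisation
Reagents that add atoms: benzyl bromide BrCc1ccccc1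
Why: Williamson etherification under acidity control, because only the 4‑OH (para to the formyl group and clearly more acidic) is deprotonated by hydrogen carbonate, so mono‑benzylation goes to O‑4 and the minor 3‑O‑ and di‑O‑benzyl products are separated off.

**Step 3**
Reactants: 2 1-[2,4-bis(benzyloxy)-6-hydroxyphenyl]ethan-1-one; 4 4-(benzyloxy)-3-hydroxybenzaldehyde (1.15 equiv)
Product: 6 (E)-1-[2,4-bis(benzyloxy)-6-hydroxyphenyl]-3-[4-(benzyloxy)-3-hydroxyphenyl]prop-2-en-1-one (chalcone), via racemic aldol adduct 5 (not isolated)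
Conditions: KOH (50% aq, 12 equiv), EtOH/THF 3:1, N2, rt, 48 h; then 1 M HCl, 0 °C, to pH 4
Reagents that add atoms: none
Why: Claisen–Schmidt crossed aldol condensation in which only 2 can enolise and only 4 carries an aldehyde, the phenoxide of 4 sits meta to the formyl group and so does not quench its electrophilicity by resonance, and E1cB dehydration of racemic 5 removes its carbinol centre and gives the thermodynamic E‑enone.

**Step 4**
Reactants: 6 chalcone
Product: 8 tri-O-benzylluteolin (5,7-bis(benzyloxy)-2-[4-(benzyloxy)-3-hydroxyphenyl]-4H-chromen-4-one), via racemic flavanone 7 (not isolated)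
Conditions: I2 (10 mol %), DMSO, 120 °C, 3 h; aq Na2S2O3 quench, filtration, recrystallisation
Reagents that add atoms: none
Why: Iodine‑catalysed oxidative cyclisation of a 2'‑hydroxychalcone (oxa‑Michael closure to 7, then iodine‑mediated dehydrogenation with DMSO as terminal oxidant), a standard flavone synthesis that tolerates benzyl ethers and a guaiacol‑type free phenol when iodine is kept catalytic, and that erases the transient C2 stereocentre of 7.

**Step 5**
Reactants: 8 tri-O-benzylluteolin
Product: 10 sodium 5,7,4'-tri-O-benzylluteolin 3'-sulfate, via pyridinium sulfate salt 9 (not isolated)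
Conditions: SO3·py (4 equiv), pyridine, 45 °C, 12 h; then aq NaHCO3 to pH 8, co‑evaporation with toluene, SiO2 (CH2Cl2/MeOH 9:1 → 85:15)
Reagents that add atoms: sulfur trioxide–pyridine complex O=S(=O)([O-])[n+]1ccccc1; sodium hydrogen carbonate [Na+].OC([O-])=O
Why: O‑sulfation of a phenol with an SO3–amine complex, regiochemically unambiguous because the 3'‑OH is the only hydroxyl left in 8, while the pyridinium‑to‑sodium exchange gives a stable neutral salt and removes pyridine, which would otherwise inhibit Pd‑catalysed benzyl ether cleavage.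

**Step 6**
Reactants: 10 sodium 5,7,4'-tri-O-benzylluteolin 3'-sulfate
Product: 11 sodium luteolin 3'-sulfate
Conditions: H2 (1 atm), 10% Pd/C, MeOH/THF/H2O 5:4:1, rt, 4–6 h (LC control); Celite, evaporation below 30 °C
Reagents that add atoms: none
Why: Catalytic hydrogenolysis of three aryl benzyl ethers at neutral pH, where the aryl sulfate monoester salt is inert and the C2=C3 bond of the γ‑pyrone is not reduced at 1 atm if the run is stopped after uptake of three equivalents of hydrogen.

**Step 7**
Reactants: 11 sodium luteolin 3'-sulfate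
Product: 12 luteolin 3'-sulfate (2-hydroxy-5-(5,7-dihydroxy-4-oxo-4H-chromen-2-yl)phenyl hydrogen sulfate)
Conditions: 0.1 M aq HCl (1.05 equiv), H2O, 0 °C; at once C18 cartridge (ice‑cold H2O wash, then H2O/MeCN 7:3); freeze‑drying
Reagents that add atoms: none
Why: Simple cation exchange (protonation of the salt with reversed‑phase desalting), workable because aryl sulfate monoesters hydrolyse only slowly in cold, dilute, water‑rich acid while the flavone core holds the product on C18 as the sodium salt by‑product is washed away.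

**Compound list**
1 | 2',4',6'-trihydroxyacetophenone (phloroacetophenone) | CC(=O)c1c(O)cc(O)cc1O | starting material
2 | 1-[2,4-bis(benzyloxy)-6-hydroxyphenyl]ethan-1-one | CC(=O)c1c(O)cc(OCc2ccccc2)cc1OCc1ccccc1 | intermediate
3 | 3,4-dihydroxybenzaldehyde (protocatechualdehyde) | O=Cc1ccc(O)c(O)c1 | starting material
4 | 4-(benzyloxy)-3-hydroxybenzaldehyde | O=Cc1ccc(OCc2ccccc2)c(O)c1 | intermediate
5 | rac-1-[2,4-bis(benzyloxy)-6-hydroxyphenyl]-3-[4-(benzyloxy)-3-hydroxyphenyl]-3-hydroxypropan-1-one (aldol adduct, not isolated) | O=C(CC(O)c1ccc(OCc2ccccc2)c(O)c1)c1c(O)cc(OCc2ccccc2)cc1OCc1ccccc1 | intermediate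
6 | (E)-1-[2,4-bis(benzyloxy)-6-hydroxyphenyl]-3-[4-(benzyloxy)-3-hydroxyphenyl]prop-2-en-1-one | O=C(/C=C/c1ccc(OCc2ccccc2)c(O)c1)c1c(O)cc(OCc2ccccc2)cc1OCc1ccccc1 | intermediate
7 | rac-5,7-bis(benzyloxy)-2-[4-(benzyloxy)-3-hydroxyphenyl]chroman-4-one (flavanone, not isolated) | O=C1CC(c2ccc(OCc3ccccc3)c(O)c2)Oc2cc(OCc3ccccc3)cc(OCc3ccccc3)c12 | intermediate
8 | 5,7-bis(benzyloxy)-2-[4-(benzyloxy)-3-hydroxyphenyl]-4H-chromen-4-one (5,7,4'-tri-O-benzylluteolin) | O=c1cc(-c2ccc(OCc3ccccc3)c(O)c2)oc2cc(OCc3ccccc3)cc(OCc3ccccc3)c12 | intermediate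
9 | pyridinium 5,7,4'-tri-O-benzylluteolin 3'-sulfate (not isolated) | O=c1cc(-c2ccc(OCc3ccccc3)c(OS(=O)(=O)[O-])c2)oc2cc(OCc3ccccc3)cc(OCc3ccccc3)c12.c1cc[nH+]cc1 | intermediate
10 | sodium 5,7,4'-tri-O-benzylluteolin 3'-sulfate | O=c1cc(-c2ccc(OCc3ccccc3)c(OS(=O)(=O)[O-])c2)oc2cc(OCc3ccccc3)cc(OCc3ccccc3)c12.[Na+] | intermediate
11 | sodium luteolin 3'-sulfate | O=c1cc(-c2ccc(O)c(OS(=O)(=O)[O-])c2)oc2cc(O)cc(O)c12.[Na+] | intermediate
12 | luteolin 3'-sulfate (achiral) | O=c1cc(-c2ccc(O)c(OS(=O)(=O)O)c2)oc2cc(O)cc(O)c12 | target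

**Totals**
Total step count: 7.
Longest linear sequence: 6 (steps 1, 3, 4, 5, 6, 7, or equally 2, 3, 4, 5, 6, 7).

**Three steps most likely to fail**

Step 3 (aldol with a free phenol). In 50% KOH both partners are phenoxides. Conversion can stall through poor solubility of the potassium salts, with Cannizzaro loss of 4. The fallback changes the protecting‑group strategy so that the electrophile is neutral. It sets out from 4 and comes back at 6. Aldehyde 4 is treated with MOMCl and iPr2NEt in CH2Cl2 to give 4-(benzyloxy)-3-(methoxymethoxy)benzaldehyde F1. This is condensed with 2 (KOH, EtOH/THF, rt) to give (E)-1-[2,4-bis(benzyloxy)-6-hydroxyphenyl]-3-[4-(benzyloxy)-3-(methoxymethoxy)phenyl]prop-2-en-1-one F2. Brief catalytic HCl in MeOH/THF at 45 °C removes the acetal and leaves the benzyl ethers untouched, returning chalcone 6. Any flavanone 7 formed by the acid is the next intermediate anyway.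

Step 5 (sulfation and isolation of an amphiphilic salt). The o‑benzyloxy phenol may react incompletely. Separating 10 from inorganic sulfate and pyridine can also cost material. The fallback replaces direct SO3 transfer by a protected, neutral sulfate diester. It sets out from 8 and comes back at 10. Flavone 8 reacts with 2,2,2‑trichloroethyl chlorosulfate, Et3N and DMAP in THF at rt to give 5,7,4'-tri-O-benzylluteolin 3'-(2,2,2-trichloroethyl sulfate) F3, which is purified by ordinary silica chromatography. Zn dust and HCOONH4 in MeOH/THF at rt cleave the trichloroethyl group reductively to give ammonium 5,7,4'-tri-O-benzylluteolin 3'-sulfate F4. One equivalent of NaOH in aqueous MeOH followed by evaporation then gives 10.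

Step 7 (liberation of the free acid). The strongly acidic monoester can hydrolyse autocatalytically while it is concentrated, and desalting on C18 may be incomplete. The fallback drops soluble mineral acid, chromatography and organic eluent in favour of a solid‑supported proton source. It sets out from 11 and comes back at 12. An ice‑cold aqueous solution of 11 is passed through a short bed of sulfonated polystyrene resin in the H⁺ form. The eluate is frozen and lyophilised directly, so the sodium stays on the resin. This fallback makes no compound outside the list: none F0.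

**Further compounds**
F1 | step 3 | 4-(benzyloxy)-3-(methoxymethoxy)benzaldehyde | COCOc1cc(C=O)ccc1OCc1ccccc1
F2 | step 3 | (E)-1-[2,4-bis(benzyloxy)-6-hydroxyphenyl]-3-[4-(benzyloxy)-3-(methoxymethoxy)phenyl]prop-2-en-1-one | COCOc1cc(/C=C/C(=O)c2c(O)cc(OCc3ccccc3)cc2OCc2ccccc2)ccc1OCc1ccccc1
F3 | step 5 | 5,7,4'-tri-O-benzylluteolin 3'-(2,2,2-trichloroethyl sulfate) | O=c1cc(-c2ccc(OCc3ccccc3)c(OS(=O)(=O)OCC(Cl)(Cl)Cl)c2)oc2cc(OCc3ccccc3)cc(OCc3ccccc3)c12
F4 | step 5 | ammonium 5,7,4'-tri-O-benzylluteolin 3'-sulfate | O=c1cc(-c2ccc(OCc3ccccc3)c(OS(=O)(=O)[O-])c2)oc2cc(OCc3ccccc3)cc(OCc3ccccc3)c12.[NH4+]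
F0 | step 7 | none | none
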